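(The data are calculated with constants of no real substance; scatter was added.)

The leftover in the grey run caught my eye first: at 120 s, monomer in chains and uncatalysed product came to 79.5% of the charge, so 20.5% was neither, and the share asked about does not count that part.

| flask | free monomer | initiator | remark | time |
|---|---|---|---|---|
| grey | 0.20 M | 1 mM | run made earlier |  |
| teal | 0.20 M | 0.50 mM | run made earlier |  |
| green | 0.20 M | 0.75 mM | run made earlier |  |
| midnight | 0.20 M | 1.0 mM | plug flow through a tube for 2.0 min, no back-mixing | 2.0 min |
| autumn | 0.20 M | 1.0 mM | everything together in a closed stirred flask, run for 2.0 min | 2.0 min |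
| spring | 0.20 M | 1.0 mM | one stirred flow tank at steady state, fed with the mixture as stated, mean residence time 2.0 min |  |
| winter | 0.20 M (fed, over 2.00 min) | 1.0 mM | all but free monomer at the start; free monomer goes in evenly over 2.00 min, the run ends at 2.0 min | 2.0 min |

| run | time / s | monomer in chains / % | uncatalysed product / % |
|---|---|---|---|
| grey | 25.0 | 32.7 | 4.3 |
| grey | 50.0 | 52.9 | 8.0 |
| grey | 80.0 | 65.0 | 9.5 |
| grey | 90.0 | 66.9 | 8.5 |
| grey | 120 | 70.1 | 9.4 |
| teal | 10.0 | 7.0 | 2.2 |
| teal | 20.0 | 14.4 | 4.6 |
| teal | 40.0 | 27.4 | 7.7 |
| teal | 80.0 | 43.2 | 11.8 |
| green | 10.0 | 10.0 | 2.5 |
| green | 20.0 | 21.0 | 4.2 |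
| green | 30.0 | 30.4 | 5.6 |
| green | 50.0 | 43.9 | 7.8 |
| green | 80.0 | 55.5 | 8.4 |

(each reading ± 0.5 percentage points)

- the set-up with the highest share of monomer in chains in all that became monomer in chains or uncatalysed product, at the outlet or at the end ("none" if the first two lie within 2 percentage points) (midnight / autumn / spring / winter / none)
- share of monomer in chains in all that became monomer in chains or uncatalysed product, at the outlet or at the end, midnight
- share of monomer in chains in all that became monomer in chains or uncatalysed product, at the outlet or at the end, autumn
- share of monomer in chains in all that became monomer in chains or uncatalysed product, at the outlet or at the end, spring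
- share of monomer in chains in all that became monomer in chains or uncatalysed product, at the outlet or at the end, winter

- the stated concentrations are those of everything mixed, before any reaction; amounts are the same in each set-up
- the feed brings no volume worth counting
- the earlier runs were made in a closed, stirred flask

So I divided one rate by the other, which takes time out. In grey, monomer in chains per uncatalysed product read 7.60 at 25.0 s and 7.46 at 120 s, although monomer in chains had grown to twice its early reading. But a scatter of 0.5 percentage points on the early reading of uncatalysed product moves that early ratio by about 0.884, so these two readings show no change beyond their scatter, and a modest drift could hide in it. From grey I read 7.46 mM⁻¹: this is g, the selectivity factor per unit of c(initiator) charged, and the share is g·c(initiator) over one plus the same. At their last readings, teal gave 7.32 mM⁻¹ and green 8.81 mM⁻¹.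

Now the question turned round. For a winner, one set-up would have to lead the next by 2 points. From grey's share of 88.2%, that means a ratio of 9.18, a factor of 1.23. The ratio would have to climb that far as free monomer falls, or differ that far between vessels at one c(initiator), and grey's two readings showed no climb of that size, within their scatter. So I reckoned midnight, autumn, spring and winter near 88.2%, with no winner.

The forecast said 88.2%, 88.2%, 91.2% and 90.6%, verdict none, on the ground that “Low monomer therefore favours chains.” We part on spring and winter, not on the verdict.

The flasks gave 88.6% in midnight, 88.6% in autumn, 88.5% in spring and 87.4% in winter, so the verdict was none; midnight's ratio was 7.77 against 7.46 from g.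

    free monomer + initiator → living end + monomer in chains (k = 1.20 M⁻¹ s⁻¹)
    free monomer + living end → monomer in chains + living end, rate k2*[living end]*[free monomer] (k = 22.0 M⁻¹ s⁻¹)
    free monomer ⇌ dormant form (K = 3.90, k = 0.00510 s⁻¹)
    free monomer → uncatalysed product (k = 0.00250 s⁻¹)
    2 initiator → spent initiator (k = 2.20 M⁻¹ s⁻¹)

Take a neighbour of winter charged with 2.5 × 10⁻⁴ M of initiator, other charges and time held. There g gives a ratio of 1.86, a share of 65.1%. That flask ended with 19.1% monomer in chains, 9.84% uncatalysed product and 52.1% of the charge as free monomer, and its share stood at 66.0%.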